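Retrosynthetic cuts, in order: (a) the ester C–O bond between the ring CH2O arm and the 3-hydroxy-3-methylglutarate half-ester; (b) the side-chain CO2H back to CH2OH and the C4=C5 alkene back to an alkyne; (c) the C1'–C5 bond (ketone plus acetylide); (d) the C4' oxygen, the C2'=C3' alkene and the C2' methyl; (e) the C5'–C6' bond of the cyclohexanone.
Enabling feature: quaternary C6' (CH3, CH2O) sits next to oxygenated C1' in the cyclohexenone ring. With C1' as a ketone this is a β-hydroxy ketone with a quaternary α-carbon, which is what a 1,2-shift in a tertiary α-hydroxy epoxide delivers.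
Forward order: cyclopentanol from a glycidate ester and a C4 bis-Grignard reagent; ring expansion to the six-membered ring (the only ring of the target); C2' methylation, dehydrogenation, C4' oxidation, ketalisation; acetylide addition at C1'; trans-reduction; acylation; deprotection; two-stage oxidation of C1.
Stereochemistry: C6' comes from methyl (R)-2-methylglycidate through stereospecific anti migration (inversion); C1' is relayed from C6' by an alkoxide-chelated acetylide addition; the glutarate carbinol comes from (R)-mevalonolactone; 2Z comes from the commercial enynol and 4E from alkoxide-directed hydroalumination.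

Key step: step 2

Remark: abscisic acid numbering is used throughout (ring C1'–C6', side chain C1–C5); the target SMILES places the C6' CH2O arm trans to the C1' hydroxyl, and the three chiral or Z-configured building blocks are taken as purchasable in isomerically pure form.

Step 1
Reactants: 1 methyl (2R)-2-methyloxirane-2-carboxylate (methyl (R)-2-methylglycidate); 2 1,4-dibromobutane
Product: 4 1-[(2R)-2-methyloxiran-2-yl]cyclopentan-1-ol, via butane-1,4-diylbis(magnesium bromide) 3 (not isolated)
Conditions: Mg, THF, 25–40 °C; then 1, THF, −78 → −30 °C; H2O work-up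
Reagents that add atoms: none
Why: Double Grignard addition to an ester: the first C–Mg end gives a ketone, the tethered second end closes the cyclopentane on it faster than anything attacks the hindered 2,2-disubstituted epoxide at low temperature, and the glycidate stereocentre is not touched.

Step 2
Reactants: 4 1-[(2R)-2-methyloxiran-2-yl]cyclopentan-1-ol
Product: 5 (2S)-2-(hydroxymethyl)-2-methylcyclohexan-1-one
Conditions: BF3·OEt2 (0.3 equiv), CH2Cl2, −78 → −40 °C; aq NaHCO3
Reagents that add atoms: none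
Why: BF3 binds the epoxide oxygen and weakens its bond to the tertiary carbon (future C6'); as that bond breaks, a ring CH2 antiperiplanar to it shifts from the carbinol carbon (future C1') to C6' while the hydroxyl lone pair forms the C1' carbonyl, which is the semipinacol rearrangement of a tertiary α-hydroxy epoxide, a known Lewis-acid reaction. The six-membered ring is closed by ring expansion through a 1,2-alkyl shift (five to six members) and not by a cyclisation, and the new C5'–C6' bond is the only skeletal bond formed. The quaternary stereocentre C6' is controlled by the glycidate-derived epoxide carbon: migration anti to the departing oxygen gives inversion, so the (R)-epoxide should deliver the (S)-ketone. The step needs a concerted shift and not a free tertiary cation, which would erode the configuration or divert to a hydride shift and an aldehyde; the electron push of the free tertiary hydroxyl, the low temperature and the weakly ionising solvent are expected to secure this. No regiochemical choice exists because either cyclopentane CH2 next to the carbinol leads to the same product.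

Step 3
Reactants: 5 (2S)-2-(hydroxymethyl)-2-methylcyclohexan-1-one
Product: 6 (2S)-2-({[tert-butyl(dimethyl)silyl]oxy}methyl)-2-methylcyclohexan-1-one
Conditions: TBSCl, imidazole, DMF, 0 °C → rt
Reagents that add atoms: tert-butyl(chloro)dimethylsilane, CC(C)(C)[Si](C)(C)Cl
Why: Silylation of the primary neopentyl alcohol with a base (imidazole) too weak to trigger retro-aldol loss of formaldehyde from the β-hydroxy ketone; the ether is needed for the enolate and oxidation steps that follow.

Step 4
Reactants: 6 (2S)-2-({[tert-butyl(dimethyl)silyl]oxy}methyl)-2-methylcyclohexan-1-one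
Product: 8 (2S)-2-({[tert-butyl(dimethyl)silyl]oxy}methyl)-2,6-dimethylcyclohexan-1-one (both C6 epimers), via lithium enolate 7 (not isolated)
Conditions: LiN(i-Pr)2 (1.05 equiv), THF, −78 °C; then MeI, −78 → 0 °C
Reagents that add atoms: iodomethane, CI
Why: Enolate alkylation in which only C2' carries α-hydrogens because C6' is quaternary, so the regiochemistry is fixed; the new methine centre need not be controlled since it becomes sp2 in step 5.

Step 5
Reactants: 8 (2S)-2-({[tert-butyl(dimethyl)silyl]oxy}methyl)-2,6-dimethylcyclohexan-1-one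
Product: 10 (6S)-6-({[tert-butyl(dimethyl)silyl]oxy}methyl)-2,6-dimethylcyclohex-2-en-1-one, via trimethylsilyl enol ether 9 (not isolated)
Conditions: TMSOTf, Et3N, CH2Cl2, 0 °C; then Pd(OAc)2 (1.1 equiv), MeCN, rt
Reagents that add atoms: none
Why: Saegusa–Ito oxidation: soft enolisation can only give the C1'–C2' silyl enol ether, and the divalent palladium enolate formed from it undergoes β-hydride elimination toward C3' to give the endocyclic trisubstituted enone.

Step 6
Reactants: 10 (6S)-6-({[tert-butyl(dimethyl)silyl]oxy}methyl)-2,6-dimethylcyclohex-2-en-1-one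
Product: 11 (6S)-6-({[tert-butyl(dimethyl)silyl]oxy}methyl)-2,6-dimethylcyclohex-2-ene-1,4-dione
Conditions: Pd(OH)2 on carbon (5 mol %), t-BuOOH (5 equiv), K2CO3 (0.25 equiv), CH2Cl2, 4 °C → rt
Reagents that add atoms: tert-butyl hydroperoxide, CC(C)(C)OO
Why: Radical γ-oxidation of an α,β-enone to the ene-1,4-dione by tert-butylperoxyl radicals, a known transformation of cyclic enones; the C4'–H bonds are the weakest in the molecule (allylic and conjugated to the enone), and the silyl ether has no comparably weak C–H bond.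

Step 7
Reactants: 11 (6S)-6-({[tert-butyl(dimethyl)silyl]oxy}methyl)-2,6-dimethylcyclohex-2-ene-1,4-dione
Product: 12 (9S)-9-({[tert-butyl(dimethyl)silyl]oxy}methyl)-7,9-dimethyl-1,4-dioxaspiro[4.5]dec-6-en-8-one
Conditions: TMSOCH2CH2OTMS, TMSOTf (5 mol %), CH2Cl2, −78 → −20 °C; pyridine quench
Reagents that add atoms: 1,2-bis(trimethylsilyloxy)ethane, C[Si](C)(C)OCCO[Si](C)(C)C
Why: Noyori ketalisation at the more accessible carbonyl: C4' lies between CH2 and CH, whereas C1' is flanked by quaternary C6' and the methyl-bearing C2', the same discrimination that gives the 4-monoketal of 2,6,6-trimethylcyclohex-2-ene-1,4-dione; the low-temperature aprotic conditions spare the silyl ether.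

Step 8
Reactants: 12 (9S)-9-({[tert-butyl(dimethyl)silyl]oxy}methyl)-7,9-dimethyl-1,4-dioxaspiro[4.5]dec-6-en-8-one
Product: 13 (9S)-9-(hydroxymethyl)-7,9-dimethyl-1,4-dioxaspiro[4.5]dec-6-en-8-one
Conditions: Bu4NF, AcOH (1:1), THF, 0 °C → rt
Reagents that add atoms: none
Why: Fluoride cleavage of the primary silyl ether, buffered with acetic acid so that no free alkoxide accumulates that could cause retro-aldol loss of formaldehyde or conjugate addition to the enone; the dioxolane is inert to fluoride.

Step 9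
Reactants: 14 (2Z)-3-methylpent-2-en-4-yn-1-ol
Product: 15 tert-butyl(dimethyl){[(2Z)-3-methylpent-2-en-4-yn-1-yl]oxy}silane
Conditions: TBSCl, imidazole, CH2Cl2, 0 °C → rt
Reagents that add atoms: tert-butyl(chloro)dimethylsilane, CC(C)(C)[Si](C)(C)Cl
Why: Routine silylation of a primary allylic alcohol, which removes the acidic OH and later distinguishes this oxygen from the ring CH2OH.

Step 10
Reactants: 13 (9S)-9-(hydroxymethyl)-7,9-dimethyl-1,4-dioxaspiro[4.5]dec-6-en-8-one; 15 tert-butyl(dimethyl){[(2Z)-3-methylpent-2-en-4-yn-1-yl]oxy}silane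
Product: 17 (8S,9S)-8-[(3Z)-5-{[tert-butyl(dimethyl)silyl]oxy}-3-methylpent-3-en-1-yn-1-yl]-9-(hydroxymethyl)-7,9-dimethyl-1,4-dioxaspiro[4.5]dec-6-en-8-ol, via lithium acetylide 16 (not isolated)
Conditions: 15 (3 equiv), n-BuLi (2.9 equiv), THF, −78 °C; then 13, −78 → −40 °C; H2O
Reagents that add atoms: none
Why: 1,2-Addition of a lithium acetylide to the hindered enone carbonyl, as used for abscisic acid side chains; the first equivalent forms the lithium alkoxide of the C6' CH2OH, whose six-membered chelate to the carbonyl oxygen holds the CH2O arm in the carbonyl plane and the C6' methyl axial, so the acetylide should enter anti to that methyl and set C1' with its hydroxyl trans to the CH2O arm.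

Step 11
Reactants: 17 (8S,9S)-8-[(3Z)-5-{[tert-butyl(dimethyl)silyl]oxy}-3-methylpent-3-en-1-yn-1-yl]-9-(hydroxymethyl)-7,9-dimethyl-1,4-dioxaspiro[4.5]dec-6-en-8-ol
Product: 18 (8R,9S)-8-[(1E,3Z)-5-{[tert-butyl(dimethyl)silyl]oxy}-3-methylpenta-1,3-dien-1-yl]-9-(hydroxymethyl)-7,9-dimethyl-1,4-dioxaspiro[4.5]dec-6-en-8-ol
Conditions: NaAlH2(OCH2CH2OMe)2 (4 equiv), THF, 0 °C → rt; H2O work-up
Reagents that add atoms: none
Why: Alkoxide-directed trans-hydroalumination of a propargylic alcohol: the C1' alkoxyaluminate delivers hydride to the distal alkyne carbon and protonolysis of the vinyl–aluminium bond gives only the 4E alkene, leaving the 2Z alkene, the dioxolane and the silyl ether intact (the change of the C8 descriptor is formal).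

Step 12
Reactants: 19 (4R)-4-hydroxy-4-methyloxan-2-one ((R)-mevalonolactone)
Product: 21 benzyl (3R)-3,5-dihydroxy-3-methylpentanoate, via potassium (R)-mevalonate 20 (not isolated)
Conditions: KOH (1.0 equiv), H2O/MeOH, rt; evaporate; then BnBr, DMF, rt
Reagents that add atoms: potassium hydroxide, [K+].[OH-]; benzyl bromide, BrCc1ccccc1
Why: Saponification of the δ-lactone followed by SN2 O-alkylation of the carboxylate masks the former lactone carbonyl as a benzyl ester and frees the C5 hydroxyl; the stereocentre is not involved.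

Step 13
Reactants: 21 benzyl (3R)-3,5-dihydroxy-3-methylpentanoate
Product: 22 (3R)-5-(benzyloxy)-3-hydroxy-3-methyl-5-oxopentanoic acid
Conditions: TEMPO (0.2 equiv), PhI(OAc)2 (2.2 equiv), MeCN/H2O (1:1), rt
Reagents that add atoms: water, O
Why: Nitroxyl-catalysed oxidation of the primary alcohol through the aldehyde hydrate to the carboxylic acid; the tertiary alcohol cannot be oxidised and the crude diol is used at once to forestall relactonisation.

Step 14
Reactants: 22 (3R)-5-(benzyloxy)-3-hydroxy-3-methyl-5-oxopentanoic acid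
Product: 23 1-benzyl 5-methyl (3R)-3-hydroxy-3-methylpentanedioate
Conditions: Me3SiCHN2, toluene/MeOH (4:1), 0 °C
Reagents that add atoms: (trimethylsilyl)diazomethane, C[Si](C)(C)C=[N+]=[N-]
Why: O-Methylation of a carboxylic acid with a diazoalkane under neutral conditions, which avoids acid or base that could exchange the two ester ends.

Step 15
Reactants: 23 1-benzyl 5-methyl (3R)-3-hydroxy-3-methylpentanedioate
Product: 24 (3S)-3-hydroxy-5-methoxy-3-methyl-5-oxopentanoic acid
Conditions: H2 (1 atm), Pd on carbon (10 %), EtOAc, rt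
Reagents that add atoms: none
Why: Hydrogenolysis of the benzyl ester leaves the methyl ester, so the former lactone carbonyl becomes the free acid; the spatial arrangement of the mevalonolactone centre is unchanged and the (S) descriptor arises only from the new priority order.

Step 16
Reactants: 18 (8R,9S)-8-[(1E,3Z)-5-{[tert-butyl(dimethyl)silyl]oxy}-3-methylpenta-1,3-dien-1-yl]-9-(hydroxymethyl)-7,9-dimethyl-1,4-dioxaspiro[4.5]dec-6-en-8-ol; 24 (3S)-3-hydroxy-5-methoxy-3-methyl-5-oxopentanoic acid
Product: 25 1-{[(8R,9S)-8-[(1E,3Z)-5-{[tert-butyl(dimethyl)silyl]oxy}-3-methylpenta-1,3-dien-1-yl]-8-hydroxy-7,9-dimethyl-1,4-dioxaspiro[4.5]dec-6-en-9-yl]methyl} 5-methyl (3R)-3-hydroxy-3-methylpentanedioate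
Conditions: 24 (1.5 equiv), EDC·HCl, DMAP, CH2Cl2, 0 °C → rt
Reagents that add atoms: none
Why: Steglich esterification in which only the primary CH2OH is acylated, the tertiary hydroxyls at C1' and in the acid being too hindered; no bond to a stereocentre is made or broken.

Step 17
Reactants: 25 1-{[(8R,9S)-8-[(1E,3Z)-5-{[tert-butyl(dimethyl)silyl]oxy}-3-methylpenta-1,3-dien-1-yl]-8-hydroxy-7,9-dimethyl-1,4-dioxaspiro[4.5]dec-6-en-9-yl]methyl} 5-methyl (3R)-3-hydroxy-3-methylpentanedioate
Product: 26 1-{[(1S,2R)-2-hydroxy-2-[(1E,3Z)-5-hydroxy-3-methylpenta-1,3-dien-1-yl]-1,3-dimethyl-5-oxocyclohex-3-en-1-yl]methyl} 5-methyl (3R)-3-hydroxy-3-methylpentanedioate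
Conditions: 1 M HCl, THF, 0 °C → rt
Reagents that add atoms: water, O
Why: Acid hydrolysis of the dioxolane and of the primary allylic silyl ether in one operation; once C4' is a ketone the C1' hydroxyl is γ to an enone and resists ionisation, and the CH2O arm is already acylated so it cannot add to C2' of the enone.

Step 18
Reactants: 26 1-{[(1S,2R)-2-hydroxy-2-[(1E,3Z)-5-hydroxy-3-methylpenta-1,3-dien-1-yl]-1,3-dimethyl-5-oxocyclohex-3-en-1-yl]methyl} 5-methyl (3R)-3-hydroxy-3-methylpentanedioate
Product: 27 1-{[(1S,2R)-2-hydroxy-1,3-dimethyl-2-[(1E,3Z)-3-methyl-5-oxopenta-1,3-dien-1-yl]-5-oxocyclohex-3-en-1-yl]methyl} 5-methyl (3R)-3-hydroxy-3-methylpentanedioate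
Conditions: MnO2 (activated, excess), CH2Cl2, rt, dark
Reagents that add atoms: none
Why: MnO2 oxidises only the primary allylic alcohol, giving the (2Z)-enal under neutral conditions that preserve the Z geometry and leave the tertiary alcohols untouched.

Step 19
Reactants: 27 1-{[(1S,2R)-2-hydroxy-1,3-dimethyl-2-[(1E,3Z)-3-methyl-5-oxopenta-1,3-dien-1-yl]-5-oxocyclohex-3-en-1-yl]methyl} 5-methyl (3R)-3-hydroxy-3-methylpentanedioate
Product: 28 (2Z,4E)-5-[(1R,6S)-1-hydroxy-6-({[(3R)-3-hydroxy-5-methoxy-3-methyl-5-oxopentanoyl]oxy}methyl)-2,6-dimethyl-4-oxocyclohex-2-en-1-yl]-3-methylpenta-2,4-dienoic acid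
Conditions: NaClO2, NaH2PO4, 2-methylbut-2-ene, t-BuOH/H2O, 0 °C → rt, dark
Reagents that add atoms: sodium chlorite, [Na+].[O-]Cl=O
Why: Pinnick oxidation of the enal to the carboxylic acid with an alkene scavenger for hypochlorous acid, which spares the diene, the enone, both esters and the tertiary alcohols and keeps the 2Z geometry.

Compound list
1 | methyl (2R)-2-methyloxirane-2-carboxylate | C[C@@]1(CO1)C(=O)OC | starting material
2 | 1,4-dibromobutane | BrCCCCBr | starting material
3 | butane-1,4-diylbis(magnesium bromide) | Br[Mg]CCCC[Mg]Br | intermediate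
4 | 1-[(2R)-2-methyloxiran-2-yl]cyclopentan-1-ol | C[C@@]1(CO1)C1(O)CCCC1 | intermediate
5 | (2S)-2-(hydroxymethyl)-2-methylcyclohexan-1-one | OC[C@]1(C)CCCCC1=O | intermediate
6 | (2S)-2-({[tert-butyl(dimethyl)silyl]oxy}methyl)-2-methylcyclohexan-1-one | CC(C)(C)[Si](C)(C)OC[C@]1(C)CCCCC1=O | intermediate
7 | lithium (6S)-6-({[tert-butyl(dimethyl)silyl]oxy}methyl)-6-methylcyclohex-1-en-1-olate | CC(C)(C)[Si](C)(C)OC[C@]1(C)CCCC=C1O[Li] | intermediate
8 | (2S)-2-({[tert-butyl(dimethyl)silyl]oxy}methyl)-2,6-dimethylcyclohexan-1-one (both C6 epimers) | CC(C)(C)[Si](C)(C)OC[C@]1(C)CCCC(C)C1=O | intermediate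
9 | tert-butyl{[(1S)-1,3-dimethyl-2-[(trimethylsilyl)oxy]cyclohex-2-en-1-yl]methoxy}dimethylsilane | CC(C)(C)[Si](C)(C)OC[C@]1(C)CCCC(C)=C1O[Si](C)(C)C | intermediate
10 | (6S)-6-({[tert-butyl(dimethyl)silyl]oxy}methyl)-2,6-dimethylcyclohex-2-en-1-one | CC(C)(C)[Si](C)(C)OC[C@]1(C)CCC=C(C)C1=O | intermediate
11 | (6S)-6-({[tert-butyl(dimethyl)silyl]oxy}methyl)-2,6-dimethylcyclohex-2-ene-1,4-dione | CC(C)(C)[Si](C)(C)OC[C@]1(C)CC(=O)C=C(C)C1=O | intermediate
12 | (9S)-9-({[tert-butyl(dimethyl)silyl]oxy}methyl)-7,9-dimethyl-1,4-dioxaspiro[4.5]dec-6-en-8-one | CC(C)(C)[Si](C)(C)OC[C@]1(C)CC2(OCCO2)C=C(C)C1=O | intermediate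
13 | (9S)-9-(hydroxymethyl)-7,9-dimethyl-1,4-dioxaspiro[4.5]dec-6-en-8-one | OC[C@]1(C)CC2(OCCO2)C=C(C)C1=O | intermediate
14 | (2Z)-3-methylpent-2-en-4-yn-1-ol | C#C/C(C)=C\CO | starting material
15 | tert-butyl(dimethyl){[(2Z)-3-methylpent-2-en-4-yn-1-yl]oxy}silane | C#C/C(C)=C\CO[Si](C)(C)C(C)(C)C | intermediate
16 | lithium (3Z)-5-{[tert-butyl(dimethyl)silyl]oxy}-3-methylpent-3-en-1-yn-1-ide | [Li]C#C/C(C)=C\CO[Si](C)(C)C(C)(C)C | intermediate
17 | (8S,9S)-8-[(3Z)-5-{[tert-butyl(dimethyl)silyl]oxy}-3-methylpent-3-en-1-yn-1-yl]-9-(hydroxymethyl)-7,9-dimethyl-1,4-dioxaspiro[4.5]dec-6-en-8-ol | OC[C@]1(C)CC2(OCCO2)C=C(C)[C@]1(O)C#C/C(C)=C\CO[Si](C)(C)C(C)(C)C | intermediate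
18 | (8R,9S)-8-[(1E,3Z)-5-{[tert-butyl(dimethyl)silyl]oxy}-3-methylpenta-1,3-dien-1-yl]-9-(hydroxymethyl)-7,9-dimethyl-1,4-dioxaspiro[4.5]dec-6-en-8-ol | OC[C@]1(C)CC2(OCCO2)C=C(C)[C@]1(O)/C=C/C(C)=C\CO[Si](C)(C)C(C)(C)C | intermediate
19 | (4R)-4-hydroxy-4-methyloxan-2-one ((R)-mevalonolactone) | O=C1C[C@](C)(O)CCO1 | starting material
20 | potassium (3R)-3,5-dihydroxy-3-methylpentanoate | [K+].[O-]C(=O)C[C@](C)(O)CCO | intermediate
21 | benzyl (3R)-3,5-dihydroxy-3-methylpentanoate | O=C(OCc1ccccc1)C[C@](C)(O)CCO | intermediate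
22 | (3R)-5-(benzyloxy)-3-hydroxy-3-methyl-5-oxopentanoic acid | O=C(OCc1ccccc1)C[C@](C)(O)CC(=O)O | intermediate
23 | 1-benzyl 5-methyl (3R)-3-hydroxy-3-methylpentanedioate | O=C(OCc1ccccc1)C[C@](C)(O)CC(=O)OC | intermediate
24 | (3S)-3-hydroxy-5-methoxy-3-methyl-5-oxopentanoic acid | COC(=O)C[C@@](C)(O)CC(=O)O | intermediate
25 | 1-{[(8R,9S)-8-[(1E,3Z)-5-{[tert-butyl(dimethyl)silyl]oxy}-3-methylpenta-1,3-dien-1-yl]-8-hydroxy-7,9-dimethyl-1,4-dioxaspiro[4.5]dec-6-en-9-yl]methyl} 5-methyl (3R)-3-hydroxy-3-methylpentanedioate | COC(=O)C[C@@](C)(O)CC(=O)OC[C@]1(C)CC2(OCCO2)C=C(C)[C@]1(O)/C=C/C(C)=C\CO[Si](C)(C)C(C)(C)C | intermediate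
26 | 1-{[(1S,2R)-2-hydroxy-2-[(1E,3Z)-5-hydroxy-3-methylpenta-1,3-dien-1-yl]-1,3-dimethyl-5-oxocyclohex-3-en-1-yl]methyl} 5-methyl (3R)-3-hydroxy-3-methylpentanedioate | COC(=O)C[C@@](C)(O)CC(=O)OC[C@]1(C)CC(=O)C=C(C)[C@]1(O)/C=C/C(C)=C\CO | intermediate
27 | 1-{[(1S,2R)-2-hydroxy-1,3-dimethyl-2-[(1E,3Z)-3-methyl-5-oxopenta-1,3-dien-1-yl]-5-oxocyclohex-3-en-1-yl]methyl} 5-methyl (3R)-3-hydroxy-3-methylpentanedioate | COC(=O)C[C@@](C)(O)CC(=O)OC[C@]1(C)CC(=O)C=C(C)[C@]1(O)/C=C/C(C)=C\C=O | intermediate
28 | (2Z,4E)-5-[(1R,6S)-1-hydroxy-6-({[(3R)-3-hydroxy-5-methoxy-3-methyl-5-oxopentanoyl]oxy}methyl)-2,6-dimethyl-4-oxocyclohex-2-en-1-yl]-3-methylpenta-2,4-dienoic acid | COC(=O)C[C@@](C)(O)CC(=O)OC[C@]1(C)CC(=O)C=C(C)[C@]1(O)/C=C/C(C)=C\C(=O)O | target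

Total step count: 19 (14 in the main line, 1 for the enynol fragment, 4 for the glutarate fragment).
Longest linear sequence: 14 steps (steps 1–8, 10, 11 and 16–19).

Steps most likely to fail

Step 2. The epoxide may ionise to an open tertiary cation before the ring CH2 migrates, which would lower the enantiomeric purity at C6' or divert material to a hydride shift (aldehyde) or to fluoride capture. The fallback keeps the same 1,2-shift but runs it on a silyl ether with a chelating Lewis acid. Compound 4 would be silylated (TMSCl, imidazole, DMF) to trimethyl({1-[(2R)-2-methyloxiran-2-yl]cyclopentyl}oxy)silane F1. F1 would then be treated with TiCl4 in CH2Cl2 at −78 °C; the silyl ether is a stronger donor for the anti shift, and aqueous work-up of the titanium aldolate returns the route at 5.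

Step 6. Hydrogen abstraction at C4' of the hindered, α-methylated enone may be slow or unselective, with competing attack at the vinylic methyl or over-oxidation. The fallback oxidises an extended enol ether by ionic chemistry instead. Compound 10 would be converted (TBSOTf, Et3N, CH2Cl2) into tert-butyl{[(1S)-2-{[tert-butyl(dimethyl)silyl]oxy}-1,3-dimethylcyclohexa-2,4-dien-1-yl]methoxy}dimethylsilane F2. Oxidation of F2 at its γ-carbon with mCPBA (NaHCO3, CH2Cl2, −20 °C; vinylogous Rubottom oxidation) should give (6S)-6-({[tert-butyl(dimethyl)silyl]oxy}methyl)-4-hydroxy-2,6-dimethylcyclohex-2-en-1-one F3 as a mixture of C4 epimers. MnO2 in CH2Cl2 would oxidise the allylic alcohol of F3 and rejoin the route at 11.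

Step 10. The lithium alkoxide of 13 may fragment by retro-aldol loss of formaldehyde, or the facial selectivity of the carbonyl addition may be poor if the internal chelate is not maintained in THF. The fallback replaces the alkoxide by an ether that is chelated by an external Lewis acid. Compound 13 would be converted (4-methoxybenzyl 2,2,2-trichloroacetimidate, catalytic La(OTf)3, toluene, rt) into (9S)-9-{[(4-methoxyphenyl)methoxy]methyl}-7,9-dimethyl-1,4-dioxaspiro[4.5]dec-6-en-8-one F4. The bromomagnesium acetylide of 15 (EtMgBr, Et2O) would be added to F4 in CH2Cl2 with MgBr2·OEt2 at −78 °C, where a six-membered magnesium chelate between the ether oxygen and the carbonyl should direct attack anti to the C6' methyl. This should give (8S,9S)-8-[(3Z)-5-{[tert-butyl(dimethyl)silyl]oxy}-3-methylpent-3-en-1-yn-1-yl]-9-{[(4-methoxyphenyl)methoxy]methyl}-7,9-dimethyl-1,4-dioxaspiro[4.5]dec-6-en-8-ol F5. DDQ in CH2Cl2/pH 7 buffer would then remove the 4-methoxybenzyl group and return the route at 17.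

Further compounds
F1 | step 2 | trimethyl({1-[(2R)-2-methyloxiran-2-yl]cyclopentyl}oxy)silane | C[C@@]1(CO1)C1(O[Si](C)(C)C)CCCC1
F2 | step 6 | tert-butyl{[(1S)-2-{[tert-butyl(dimethyl)silyl]oxy}-1,3-dimethylcyclohexa-2,4-dien-1-yl]methoxy}dimethylsilane | CC(C)(C)[Si](C)(C)OC[C@]1(C)CC=CC(C)=C1O[Si](C)(C)C(C)(C)C
F3 | step 6 | (6S)-6-({[tert-butyl(dimethyl)silyl]oxy}methyl)-4-hydroxy-2,6-dimethylcyclohex-2-en-1-one (both C4 epimers) | CC(C)(C)[Si](C)(C)OC[C@]1(C)CC(O)C=C(C)C1=O
F4 | step 10 | (9S)-9-{[(4-methoxyphenyl)methoxy]methyl}-7,9-dimethyl-1,4-dioxaspiro[4.5]dec-6-en-8-one | COc1ccc(COC[C@]2(C)CC3(OCCO3)C=C(C)C2=O)cc1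
F5 | step 10 | (8S,9S)-8-[(3Z)-5-{[tert-butyl(dimethyl)silyl]oxy}-3-methylpent-3-en-1-yn-1-yl]-9-{[(4-methoxyphenyl)methoxy]methyl}-7,9-dimethyl-1,4-dioxaspiro[4.5]dec-6-en-8-ol | COc1ccc(COC[C@]2(C)CC3(OCCO3)C=C(C)[C@]2(O)C#C/C(C)=C\CO[Si](C)(C)C(C)(C)C)cc1
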